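The synthesis rests on cutting the diaryl ether bond between O-2 of ring A and C4 of the phthalide ring B (phthalide numbering), the bond that closes the seven-membered dioxepinone. C4 is the only C–H of ring B and lies para to the C7 phenol and ortho to the C5 ester oxygen, so a dehydrogenative phenol coupling of a depside forges this bond and completes the tetracyclic depsidone in one operation, without prefunctionalisation. The precursor is the ester of a 3-O-benzyl salicylic acid (ring A) with a 5,7-dihydroxyphthalide whose lactol is masked as a methyl pseudo-ester. The labile lactol stereocentre is set at the end by acylative dynamic kinetic resolution and enzymatic deacetylation.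

Key step: step 10

Assumption: the free lactol epimerises in solution through its ring-opened formyl acid, so the (R) configuration is fixed in acetate 19 (catalyst antipode chosen in a trial run, assignment to be secured by X-ray analysis) and the target is delivered as a solid isolated cold at neutral pH; aldehyde 1 is taken as a catalogue compound.

Step 1
Reactants: 1 2,3,4-trimethoxy-6-methylbenzaldehyde
Product: 2 2,3-dihydroxy-4-methoxy-6-methylbenzaldehyde
Conditions: BCl3 (3.5 equiv), CH2Cl2, 0 °C → rt; then H2O
Reagents that add atoms: none
Why: Chelation-controlled Lewis-acid ether cleavage, in which BCl3 bound to the formyl oxygen cleaves the ortho 2-methoxy group and the resulting aryloxyboron chloride cleaves the neighbouring 3-methoxy group through a cyclic catechol borate, while the remote 4-methoxy group lacks this assistance and should survive.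

Step 2
Reactants: 2 2,3-dihydroxy-4-methoxy-6-methylbenzaldehyde
Product: 3 3-benzyloxy-2-hydroxy-4-methoxy-6-methylbenzaldehyde
Conditions: NaH (2.2 equiv), DMSO, rt; BnBr (1.0 equiv), rt; then 1 M HCl
Reagents that add atoms: benzyl bromide, BrCc1ccccc1
Why: Williamson ether synthesis on the dianion, where the 2-phenoxide is tied up in a chelate with the formyl group so that the 3-phenoxide is the more nucleophilic oxygen and should take the single equivalent of benzyl bromide.

Step 3
Reactants: 3 3-benzyloxy-2-hydroxy-4-methoxy-6-methylbenzaldehyde
Product: 4 3-benzyloxy-2-hydroxy-4-methoxy-6-methylbenzoic acid (fragment 1)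
Conditions: NaClO2, NaH2PO4, 2-methyl-2-butene (excess), t-BuOH/THF/H2O, 0 °C → rt
Reagents that add atoms: sodium chlorite, [Na+].[O-]Cl=O
Why: Pinnick oxidation, in which chlorous acid adds to the aldehyde and fragments to the acid and HOCl, the excess alkene trapping the HOCl before it can chlorinate the electron-rich ring, while the phenol and the benzyl ether are tolerated at pH 3–4.

Step 4
Reactants: 5 2,6-dimethoxytoluene
Product: 6 1-bromo-2,4-dimethoxy-3-methylbenzene
Conditions: NBS (1.0 equiv), MeCN, 0 °C → rt
Reagents that add atoms: N-bromosuccinimide, O=C1CCC(=O)N1Br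
Why: Electrophilic aromatic bromination at the position that is ortho to one methoxy group and para to the other, which should stop after one bromine because the product is deactivated.

Step 5
Reactants: 6 1-bromo-2,4-dimethoxy-3-methylbenzene
Product: 8 N,N-diethyl-2,4-dimethoxy-3-methylbenzamide, via (2,4-dimethoxy-3-methylphenyl)lithium 7 (not isolated)
Conditions: n-BuLi, THF, −78 °C; then ClCONEt2, −78 °C → rt
Reagents that add atoms: diethylcarbamoyl chloride, CCN(CC)C(Cl)=O; n-butyllithium, [Li]CCCC (supplies only the lithium of 7)
Why: Bromine–lithium exchange followed by addition–elimination of the aryllithium on the carbamoyl chloride, which should stop at the tertiary amide because that amide is a poor electrophile at low temperature.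

Step 6
Reactants: 8 N,N-diethyl-2,4-dimethoxy-3-methylbenzamide
Product: 10 N,N-diethyl-6-formyl-2,4-dimethoxy-3-methylbenzamide, via [2-(diethylcarbamoyl)-3,5-dimethoxy-4-methylphenyl]lithium 9 (not isolated)
Conditions: s-BuLi, TMEDA, THF, −78 °C; then DMF, −78 → 0 °C; then H2O
Reagents that add atoms: N,N-dimethylformamide, CN(C)C=O; sec-butyllithium, CCC(C)[Li] (supplies only the lithium of 9)
Why: Directed ortho-metalation, in which the tertiary amide is the strongest director on the ring and C6 is its only free ortho position, followed by formylation with DMF through a hemiaminal alkoxide that releases the aldehyde on quench.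

Step 7
Reactants: 10 N,N-diethyl-6-formyl-2,4-dimethoxy-3-methylbenzamide
Product: 11 rac-3-hydroxy-5,7-dimethoxy-6-methylphthalide
Conditions: 3 M HCl, 1,4-dioxane, reflux
Reagents that add atoms: water, O
Why: Acid hydrolysis with neighbouring-group assistance, the known conversion of ortho-formyl benzamides into 3-hydroxyphthalides, in which the aldehyde hydrate attacks the adjacent protonated amide in a 5-exo-trig closure and expels diethylamine to give the ring-closed lactol as a racemate.

Step 8
Reactants: 11 rac-3-hydroxy-5,7-dimethoxy-6-methylphthalide
Product: 13 rac-5,7-dihydroxy-3-methoxy-6-methylphthalide (fragment 2), via rac-3,5,7-trihydroxy-6-methylphthalide 12 (not isolated)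
Conditions: BBr3 (5 equiv), CH2Cl2, −78 °C → rt; then MeOH, 0 °C → reflux
Reagents that add atoms: methanol, CO
Why: BBr3 ether cleavage (bromide attacks the methyl group of each boron-complexed aryl ether) followed by methanolysis of the boron esters, after which the HBr formed catalyses Fischer-type acetalisation of lactol 12 to the cyclic methyl pseudo-ester through the phthalidyl oxocarbenium ion, the large excess of methanol outcompeting any arene nucleophile and C3 staying racemic.

Step 9
Reactants: 4 3-benzyloxy-2-hydroxy-4-methoxy-6-methylbenzoic acid (fragment 1); 13 rac-5,7-dihydroxy-3-methoxy-6-methylphthalide (fragment 2)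
Product: 14 depside, 7-hydroxy-3-methoxy-6-methyl-1-oxo-1,3-dihydroisobenzofuran-5-yl 3-benzyloxy-2-hydroxy-4-methoxy-6-methylbenzoate (racemic at C3)
Conditions: DCC (1.1 equiv), dry THF/toluene, 0 °C → rt
Reagents that add atoms: none
Why: Carbodiimide (Steglich-type) esterification through the O-acylisourea, the standard way of assembling para-depsides, which should acylate the 5-hydroxyl as the only unchelated phenol because the 7-hydroxyl is hydrogen-bonded to the lactone carbonyl and the 2-hydroxyl of 4 to its own carboxyl group.

Step 10
Reactants: 14 depside (racemic at C3)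
Product: 16 benzyl-protected depsidone methyl pseudo-ester (racemic at C3), via C4-sp3 dienone tautomer 15 (not isolated)
Conditions: activated MnO2 (tetravalent manganese, 15 equiv), dry CH2Cl2, about 1 mM, rt, argon
Reagents that add atoms: none
Why: Activated MnO2 removes a hydrogen atom from each of the two phenols at its surface, and the ring A 2-oxyl radical then bonds to C4 of ring B, the carbon that carries the spin density para to the C7 oxyl, giving the cross-conjugated dienone 15, which enolises back to the C7 phenol with loss of the former C4–H. The closest known reaction type is the MnO2-mediated oxidative cyclisation of para-depsides to depsidones, the laboratory form of the phenoxyl coupling of depsidone biosynthesis. The seven-membered 1,4-dioxepin-5-one ring closes by intramolecular O–C(aryl) radical pairing across the ester tether, which has to turn into its s-cis, lactone-like conformation; the ring is built from O-2, C2 and C1 of ring A, the ester C(=O)–O unit, and C5 and C4 of ring B. No stereocentre is created, since the sp3 C4 of 15 is lost on enolisation and the acetal carbon C3 stays racemic. The step needs intramolecular O–C coupling in preference to intermolecular C–C or C–O coupling at the free C5–H of ring A (para to its oxyl), which is secured by high dilution, by the tether holding O-2 over the only C–H of ring B, and by the methoxy and methyl groups flanking ring A C5. Over-oxidation is limited because O-3 of ring A is benzylated, so no ortho-quinone can form, and because the lactol is masked as an acetal that MnO2 does not touch.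

Step 11
Reactants: 16 benzyl-protected depsidone methyl pseudo-ester (racemic at C3)
Product: 17 debenzylated depsidone methyl pseudo-ester (ring A 3-OH free, racemic at C3)
Conditions: H2 (1 atm), palladium on carbon (10% Pd), EtOAc, rt
Reagents that add atoms: none
Why: Catalytic hydrogenolysis of the benzyl aryl ether on zerovalent palladium under neutral conditions, which should leave the aryl ester, the lactone and the acetal untouched because the acetal carbon sits on an electron-poor ring and is not activated by acid.

Step 12
Reactants: 17 debenzylated depsidone methyl pseudo-ester (racemic at C3)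
Product: 18 racemic lactol (racemic form of the target, C3 epimers interconverting)
Conditions: 2 M HCl/THF (1:2), 45 °C
Reagents that add atoms: water, O
Why: Acid-catalysed hydrolysis of the cyclic acetal (pseudo-ester) through the phthalidyl oxocarbenium ion, which water captures to give the lactol as an interconverting racemate, while the depsidone aryl ester, robust towards aqueous acid, should stay closed.

Step 13
Reactants: 18 racemic lactol
Product: 19 (R)-triacetate (acetates on the lactol oxygen at C3, on ring A O-3 and on ring B O-7)
Conditions: Ac2O (5 equiv), i-Pr2NEt (4 equiv), one enantiomer of 7-benzyloxy-6,7-dihydro-5H-pyrrolo[1,2-a]imidazole (C13H14N2O, 10 mol %), CH2Cl2/toluene, −30 °C → rt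
Reagents that add atoms: acetic anhydride, CC(=O)OC(C)=O
Why: Acylative dynamic kinetic resolution, known for 3-hydroxyphthalides, in which the amine base keeps the lactol enantiomers in rapid equilibrium through the ring-opened formyl carboxylate while the chiral N-acetylimidazolium ion transfers acetyl faster to one of them, so that the new (R) centre is set by the catalyst (its antipode being chosen accordingly) and the two phenols are acetylated in the same pot without stereochemical consequence.

Step 14
Reactants: 19 (R)-triacetate
Product: 20 target CNP0211607.1, (R)-lactol
Conditions: pig liver esterase, 0.1 M phosphate buffer pH 7.0/acetone (9:1), 4 °C; product filtered off cold as it precipitates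
Reagents that add atoms: none
Why: Enzymatic ester hydrolysis through an acyl-enzyme intermediate cleaves each acetate at the acyl–oxygen bond, so the C3–O bond is never broken and the (R) configuration is retained, while neutral pH, low temperature and precipitation of the product keep ring–chain epimerisation slow.

Compound list
1 | 2,3,4-trimethoxy-6-methylbenzaldehyde | COc1cc(C)c(C=O)c(OC)c1OC | starting material
2 | 2,3-dihydroxy-4-methoxy-6-methylbenzaldehyde | COc1cc(C)c(C=O)c(O)c1O | intermediate
3 | 3-benzyloxy-2-hydroxy-4-methoxy-6-methylbenzaldehyde | COc1cc(C)c(C=O)c(O)c1OCc1ccccc1 | intermediate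
4 | 3-benzyloxy-2-hydroxy-4-methoxy-6-methylbenzoic acid (fragment 1) | COc1cc(C)c(C(=O)O)c(O)c1OCc1ccccc1 | intermediate
5 | 2,6-dimethoxytoluene | COc1cccc(OC)c1C | starting material
6 | 1-bromo-2,4-dimethoxy-3-methylbenzene | COc1ccc(Br)c(OC)c1C | intermediate
7 | (2,4-dimethoxy-3-methylphenyl)lithium | [Li]c1ccc(OC)c(C)c1OC | intermediate (not isolated)
8 | N,N-diethyl-2,4-dimethoxy-3-methylbenzamide | CCN(CC)C(=O)c1ccc(OC)c(C)c1OC | intermediate
9 | [2-(diethylcarbamoyl)-3,5-dimethoxy-4-methylphenyl]lithium | [Li]c1cc(OC)c(C)c(OC)c1C(=O)N(CC)CC | intermediate (not isolated)
10 | N,N-diethyl-6-formyl-2,4-dimethoxy-3-methylbenzamide | CCN(CC)C(=O)c1c(C=O)cc(OC)c(C)c1OC | intermediate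
11 | rac-3-hydroxy-5,7-dimethoxy-6-methylphthalide | OC1OC(=O)c2c(OC)c(C)c(OC)cc12 | intermediate
12 | rac-3,5,7-trihydroxy-6-methylphthalide | OC1OC(=O)c2c(O)c(C)c(O)cc12 | intermediate (not isolated)
13 | rac-5,7-dihydroxy-3-methoxy-6-methylphthalide (fragment 2) | COC1OC(=O)c2c(O)c(C)c(O)cc12 | intermediate
14 | depside: 7-hydroxy-3-methoxy-6-methyl-1-oxo-1,3-dihydroisobenzofuran-5-yl 3-benzyloxy-2-hydroxy-4-methoxy-6-methylbenzoate, racemic at C3 | COc1cc(C)c(C(=O)Oc2cc3C(OC)OC(=O)c3c(O)c2C)c(O)c1OCc1ccccc1 | intermediate
15 | dienone tautomer of 16: C4 of ring B is sp3 and carries H and the ring A oxygen, C7 is a ketone, C5=C6 and C3a=C7a are double bonds | COc1cc(C)c2c(c1OCc1ccccc1)OC1C(=C(C)C(=O)C3=C1C(OC)OC3=O)OC2=O | intermediate (not isolated)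
16 | protected depsidone: ring A (3-benzyloxy, 4-methoxy, 6-methyl) joined to the phthalide ring B (3-methoxy acetal, 6-methyl, 7-hydroxy) by the ester C(=O)–O–C5 and the ether O-2–C4; racemic at C3 | COc1cc(C)c2c(c1OCc1ccccc1)Oc1c(c(C)c(O)c3c1C(OC)OC3=O)OC2=O | intermediate
17 | debenzylated depsidone methyl pseudo-ester: 16 with free 3-OH on ring A; racemic at C3 | COc1cc(C)c2c(c1O)Oc1c(c(C)c(O)c3c1C(OC)OC3=O)OC2=O | intermediate
18 | racemic lactol: 17 with OH in place of OMe at the phthalide carbon C3 (racemic target) | COc1cc(C)c2c(c1O)Oc1c(c(C)c(O)c3c1C(O)OC3=O)OC2=O | intermediate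
19 | (R)-triacetate: 18 acetylated at the lactol oxygen (C3, R), at ring A O-3 and at ring B O-7 | COc1cc(C)c2c(c1OC(C)=O)Oc1c(c(C)c(OC(C)=O)c3c1[C@H](OC(C)=O)OC3=O)OC2=O | intermediate
20 | CNP0211607.1, (R)-lactol | COc1cc(C)c2c(c1O)Oc1c(c(C)c(O)c3c1[C@H](O)OC3=O)OC2=O | target

Total step count: 14. Longest linear sequence: 11 steps (from 5 to 20, steps 4–14); the ring A branch (steps 1–3) joins at step 9.

Steps most likely to fail

Step 10 (ring closure). The phenoxyl radicals may couple between molecules (C–C or C–O at the free C5–H of ring A) or be oxidised further before the ester tether reaches its s-cis geometry, or the chelated ring B phenol may resist oxidation altogether. The fallback replaces dehydrogenative coupling by a halide-based C–O coupling; it sets out from phthalide 13 and acid 4 and returns to the route at 16. Bromination of 13 with NBS (MeCN, 0 °C) at its single aromatic C–H should give rac-4-bromo-5,7-dihydroxy-3-methoxy-6-methylphthalide F1. DCC esterification of F1 with 4 under the conditions of step 9 should give the bromo-depside F2. An intramolecular Ullmann diaryl ether synthesis (copper monoiodide CuI, N,N-dimethylglycine, Cs2CO3, dry 1,4-dioxane, 90 °C) would then join O-2 of ring A to C4 and deliver 16.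

Step 13 (resolution). Discrimination between the lactol enantiomers next to the bulky C4 aryloxy group may be poor, racemisation may be slow relative to acylation, or acetate may form unselectively through a mixed anhydride of the ring-opened carboxylate. The fallback replaces catalytic stereoconvergence by physical resolution with recycling; it sets out from 18 and returns at 19. Exhaustive acetylation (Ac2O, pyridine, catalytic 4-(dimethylamino)pyridine, CH2Cl2, rt) should give the racemic triacetate F3. Preparative chromatography on a polysaccharide-based chiral stationary phase would separate 19 from its enantiomer, the (S)-triacetate F4. F4 is returned to 18 by the hydrolysis of step 14 followed by equilibration of the lactol in solution.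

Step 14 (release of the lactol). The freed lactol may epimerise through the open formyl acid during slow enzymatic turnover of a poorly soluble, hindered substrate in water, or cleavage of the 7-O-acetate may stay incomplete. The fallback releases the lactol by hydrogenolysis in an aprotic neutral medium instead of by hydrolysis; it sets out from 18 and returns at 20. Benzyl chloroformate and pyridine (CH2Cl2, 0 °C) should give the racemic tris(benzyl carbonate) F5. Chromatography on a chiral stationary phase would give the tris(benzyl carbonate) enantiomer with the spatial arrangement of 20 at C3 F6 (named S only because the carbonate oxygen now outranks the lactone oxygen) and the antipodal tris(benzyl carbonate) F7. Hydrogenolysis of F6 (H2, palladium on carbon, EtOAc, 0 °C) cleaves the three O–benzyl bonds and the carbonic acids lose CO2, so 20 would be obtained after cold filtration and evaporation without the C3–O bond being broken. F7 is recycled by the same hydrogenolysis and equilibration to 18.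

Further compounds
F1 | step 10 | rac-4-bromo-5,7-dihydroxy-3-methoxy-6-methylphthalide | COC1OC(=O)c2c(O)c(C)c(O)c(Br)c12
F2 | step 10 | bromo-depside: 4-bromo-7-hydroxy-3-methoxy-6-methyl-1-oxo-1,3-dihydroisobenzofuran-5-yl 3-benzyloxy-2-hydroxy-4-methoxy-6-methylbenzoate, racemic at C3 | COc1cc(C)c(C(=O)Oc2c(Br)c3C(OC)OC(=O)c3c(O)c2C)c(O)c1OCc1ccccc1
F3 | step 13 | racemic triacetate of 18 | COc1cc(C)c2c(c1OC(C)=O)Oc1c(c(C)c(OC(C)=O)c3c1C(OC(C)=O)OC3=O)OC2=O
F4 | step 13 | (S)-triacetate, enantiomer of 19 | COc1cc(C)c2c(c1OC(C)=O)Oc1c(c(C)c(OC(C)=O)c3c1[C@@H](OC(C)=O)OC3=O)OC2=O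
F5 | step 14 | racemic tris(benzyl carbonate) of 18 (carbonates on the lactol oxygen, ring A O-3 and ring B O-7) | COc1cc(C)c2c(c1OC(=O)OCc1ccccc1)Oc1c(c(C)c(OC(=O)OCc4ccccc4)c3c1C(OC(=O)OCc4ccccc4)OC3=O)OC2=O
F6 | step 14 | tris(benzyl carbonate) with the spatial arrangement of 20 at C3, descriptor S | COc1cc(C)c2c(c1OC(=O)OCc1ccccc1)Oc1c(c(C)c(OC(=O)OCc4ccccc4)c3c1[C@H](OC(=O)OCc4ccccc4)OC3=O)OC2=O
F7 | step 14 | antipodal tris(benzyl carbonate), descriptor R | COc1cc(C)c2c(c1OC(=O)OCc1ccccc1)Oc1c(c(C)c(OC(=O)OCc4ccccc4)c3c1[C@@H](OC(=O)OCc4ccccc4)OC3=O)OC2=O
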